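**Conventions and one assumption.** Core atoms keep the target's numbering in every intermediate: C1 (methyl-bearing fusion carbon), C2 (OAc), C3, C4 (OH, isopropyl), C5 (fusion CH), C6 (anisoyloxy), C7, C8/C9 (epoxide), C10 (OH); C15 is the C1 methyl. β is the face of the C1 methyl, α the opposite face. In the bicyclo[3.1.0]hexanes C1, C5 and C10 form the cyclopropane, and "exo" on C10 means cis to the C1 and C5 substituents. Assumption: (R)-4-(tert-butyldimethylsilyloxy)cyclopent-2-en-1-one (1) is bought as the single enantiomer; its stereocentre becomes C2.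

## Analysis of the target

Compound 27 (CNP0371526.1) is a daucane-type diester built on a trans-fused hydroazulene: a cyclopentane (C1–C5) fused through C1–C5 to a cycloheptane (C5–C10, C1). It has eight stereocentres: quaternary C1 (β-methyl), C2 (β-OAc), C4 (β-OH, α-isopropyl), C5 (α-H), C6 (α-anisoyloxy), C8 and C9 (α-epoxide, β-methyl on C8) and C10 (β-OH). The oxygens at C2, C4 and C10 share the face of the angular methyl, whereas H5, the C6 oxygen and the epoxide lie on the other face. Sensitive points are the trisubstituted epoxide next to a free secondary alcohol (Payne shift, acid opening), two different esters close to free hydroxyls (the C2 acetate and the C10 hydroxyl are 1,3-cis, so acyl migration is possible), and the tertiary C4 hydroxyl, which is β to C6 and can be lost by dehydration or retro-aldol whenever C6 is a ketone. The hard parts are the quaternary C1 surrounded by three stereocentres (C2, C5, C10), a seven-membered ring functionalised at five of its carbons, and four oxygens that must end up differentiated (two different esters, two free alcohols). The strategy rests on one observation: the seven-membered ring hangs on C1, carries oxygen at C6 and functionality from C8 to C10, which is the imprint of a cis-divinylcyclopropane rearrangement in which C1, C5 and C10 were the three-membered ring, C6 an enol ether carbon and C9=C10 an alkene.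

## Retrosynthetic reasoning

**27 ⇒ 26 ⇒ 25.** The last bonds cut are the O–Si bond at C10 and the two C–O bonds of the epoxide. The epoxide is the most fragile group and is therefore made last. It must sit on the α face, anti to the 10β oxygen. A free 10-hydroxyl would steer a peracid to the β face, so it is masked as the triethylsilyl ether 25, whose bulk adds to that of the C1 methyl.

**24 ⇒ 22 (through 23).** The C10–O bond is cut with allylic transposition, back to the C9=C10 alkene 22. The forward reaction is a photo-oxygenation (ene reaction). C1 is quaternary, so the only allylic hydrogen is on C8: oxygen must enter at C10 and the alkene must move to C8=C9. The ene reaction is suprafacial, so oxygen arrives on the face of the C8 hydrogen, which is β. This is the configuration required at C10, and no C10 ketone has to be made and reduced.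

**22 ⇒ 21 ⇒ 20 ⇒ 19.** The two ester C–O bonds are cut in an order set by differentiation. The C2 acetate is introduced before the C10 hydroxyl exists, because both are neopentyl secondary alcohols on C1 and could not be told apart. The C6 anisoate is introduced before C2 is unmasked. The tertiary C4 hydroxyl does not acylate and needs no protection.

**19 ⇒ 18.** The C6–H bond is cut back to the ketone. The β face of this ketone carries the angular methyl, so an external hydride would be expected from the α face and give the wrong epimer. The free 4β-hydroxyl is therefore used to deliver hydride internally to the β face, which gives the 6α-alcohol (1,3-anti diol). This is why C4 carries only a trimethylsilyl group that is lost when the ketone is unveiled.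

**18 ⇒ 17.** The C5–H bond and two O–Si bonds are cut: 17 is the silyl enol ether of ketone 18. Its cleavage has to set C5 with the hydrogen α (trans ring fusion).

**17 ⇒ 16 ⇒ 15 (key disconnection).** The C7–C8 bond is cut and C5–C10 reconnected, turning the cycloheptadiene into a cis-divinylcyclopropane. This is chosen over any direct seven-ring closure because C1 is then quaternary in a small ring, where it is easy to make, and is never formed on the seven-membered ring. The same step leaves C6 as an enol ether and a C9=C10 alkene placed for the transposition above. The forward reaction needs the siloxyvinyl group on C5 and an E-propenyl group on C10 cis to each other, and a boat transition state.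

**15 ⇒ 14 ⇒ 13 ⇒ 12.** The C8=C9 bond is cut (olefination of aldehyde 14), and redox adjustment leads back to lactone 12. In 12 the carbons C6 and C9 are tied together by the lactone on one side of the cyclopropane, so the cis relationship demanded by the key step follows from connectivity and not from a selectivity.

**12 ⇒ 11 ⇒ 10.** C1–C10 and C5–C10 are cut: a carbenoid from diazoacetate 11, tethered through the C6 oxygen, adds across the C1=C5 bond. An intermolecular ylide cyclopropanation of the corresponding enone was considered and not chosen: the exo position on C10 is cis to both fusion substituents and is the more hindered one, and the tetrasubstituted, twisted enone is a poor acceptor. The tethered carbenoid answers both points. It must add on the α face, anti to the two silyloxy groups; the (R)-carbinol centre at C6 reinforces this because its methyl sits on the convex side of the new lactone only in the α-face transition state.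

**10 ⇒ 9 ⇒ 8 ⇒ 6 (through 7).** The C6–H bond (reagent-controlled ketone reduction), one O–Si bond and the C4–isopropyl bond are cut. The isopropyl group is added to cyclopentenone 6 anti to the C2 silyloxy group, which gives the cis-1,3-dioxygen pattern. It is done on the monocycle because, once the cyclopropane exists, a C4 ketone would be attacked from the convex face and give the wrong epimer. The acetyl group travels through this step as its ethoxyvinyl ether.

**6 ⇒ 4 + 5 ⇒ 3 ⇒ 2 ⇒ 1.** The C5–C6 bond is cut to iodoenone 4 and stannane 5 (Stille coupling). The iodide comes from enone 3, and the C1 methyl from conjugate addition to 1 followed by re-oxidation. Compound 1 supplies C2, from which every other stereocentre is derived.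

## Alternatives that were turned down

**Alternative 1: angular methyl by hydroxyl-directed cyclopropanation.** The disconnection is the C1–C15 bond, made last. In the forward step a zinc carbenoid, held by the C2 and C4 hydroxyls, adds to the silyloxy-substituted C1=C10 bond of dienol ether A2 on the β face and gives siloxycyclopropane A1; opening of its C10–C15 bond would then release the methyl group and a C10 carbonyl. In its favour: the quaternary centre is made under the control of two hydroxyls that both sit on the required face, the electron-rich enol ether alkene is naturally preferred over C8=C9, and the anisoate is already in place. Against it: the step creates one carbon only, so the complete hydroazulene with the C5 configuration must already exist without the methyl group. The C1=C10 enol ether is a tetrasubstituted ring-fusion alkene, and its formation has to compete with γ-deprotonation of the enone. The acid needed to open A1 meets a tertiary alcohol and an allylic system. On facial control at C1 this alternative is stronger than the chosen route, which relies on a tethered carbenoid and a temporary C6 centre. The chosen route offers in exchange one step that builds the seven-membered ring and places the C6 oxygen and the C9=C10 alkene.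

**Alternative 2: cyclopentanone by carbenoid C–H insertion.** The disconnection is C3–C4. In the forward step the rhodium carbenoid from diazomethyl ketone A4 inserts into the C4–H bond next to the silyloxy group (1,5-insertion, retention) and closes cyclopentanone A3. In its favour: five-ring formation by 1,5-insertion is the most reliable mode, the oxygen activates the C–H bond, and retention makes the tertiary C4 centre from an easily set secondary carbinol. On C4 it is as strong as, or stronger than, the Grignard addition used here. Against it: A4 needs three contiguous stereocentres (quaternary C1, C5, C4) assembled on an open chain. The C–H bond to be attacked is a methine flanked by isopropyl and a bulky silyl ether, with the isopropyl methine and the CH2O group as competitors. A3 contains nothing of the seven-membered ring, so C7, C8, C9, the ring closure and all functionality from C6 to C10 would follow in a long sequence, and the C2 ketone would still need a β-selective reduction. The chosen route pays for its weaker C4 control with a precursor whose single rearrangement delivers the whole seven-membered ring.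

**Alternative 3: transannular enolate–epoxide cyclisation.** The disconnection is C1–C5 across a ten-membered ring. In the forward step the C1 enolate of epoxy cyclodecenone A6 opens the C4–C5 epoxide at C5 with inversion and gives trans-fused hydroazulenone A5; one bond makes both rings, C1, C5 and the free C4 hydroxyl, and leaves the C10 enone and the C8=C9 alkene in place. In step economy and convergence this is stronger than the chosen route. Against it: A6 is a ten-membered ring with several stereo-elements, itself a hard target. Enolisation of the hindered C1 methine must beat γ-deprotonation of the enone and retro-aldol or β-elimination of the C2 oxygen. The enolate, C5 and the leaving oxygen must be collinear, which depends on the ring conformer, as does the configuration of the new quaternary centre. The chosen route gives up some convergence for a pericyclic step whose stereochemical course is fixed by alkene geometry and a small ring, with every centre under separate control.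

Key step: step 13

## Route

Step 1
Reactants: 1 (R)-4-(tert-butyldimethylsilyloxy)cyclopent-2-en-1-one
Product: 2 (3R,4R)-4-(tert-butyldimethylsilyloxy)-3-methyl-1-(trimethylsilyloxy)cyclopent-1-ene
Conditions: Me2CuLi (from MeLi, CuI), TMSCl, THF, −78 °C
Reagents that add atoms: lithium dimethylcuprate, [Li+].C[Cu-]C; chlorotrimethylsilane, C[Si](C)(C)Cl
Why: Cuprate conjugate addition anti to the silyloxy group; TMSCl traps the enolate before it can expel the β-silyloxide. The new C1 centre is transient (removed in step 2).

Step 2
Reactants: 2 (3R,4R)-4-(tert-butyldimethylsilyloxy)-3-methyl-1-(trimethylsilyloxy)cyclopent-1-ene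
Product: 3 (R)-4-(tert-butyldimethylsilyloxy)-3-methylcyclopent-2-en-1-one
Conditions: Pd(OAc)2 (1.05 equiv), MeCN, rt
Reagents that add atoms: none
Why: Saegusa–Ito oxidation: the palladium enolate at C5 can only eliminate the C1 hydrogen, which returns the enone with the methyl group on the β-carbon; C2 is untouched.

Step 3
Reactants: 3 (R)-4-(tert-butyldimethylsilyloxy)-3-methylcyclopent-2-en-1-one
Product: 4 (R)-4-(tert-butyldimethylsilyloxy)-2-iodo-3-methylcyclopent-2-en-1-one
Conditions: I2, TMSN3, pyridine, CH2Cl2, 0 °C
Reagents that add atoms: iodine, II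
Why: α-Iodination of an enone by conjugate addition of azide, iodination of the enol ether and elimination; the small azide nucleophile should tolerate the β-methyl group.

Step 4
Reactants: 4 (R)-4-(tert-butyldimethylsilyloxy)-2-iodo-3-methylcyclopent-2-en-1-one; 5 tributyl(1-ethoxyethenyl)stannane
Product: 6 (R)-4-(tert-butyldimethylsilyloxy)-2-(1-ethoxyethenyl)-3-methylcyclopent-2-en-1-one
Conditions: Pd2(dba)3 (2.5 mol%), AsPh3 (10 mol%), CuI (10 mol%), NMP, rt
Reagents that add atoms: none
Why: Stille coupling of an α-iodoenone, a reactive electrophile; the ethoxyvinyl group is a masked acetyl that does not compete with the ring ketone in step 5.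

Step 5
Reactants: 6 (R)-4-(tert-butyldimethylsilyloxy)-2-(1-ethoxyethenyl)-3-methylcyclopent-2-en-1-one
Product: 8 1-[(3R,5R)-3-(tert-butyldimethylsilyloxy)-5-hydroxy-2-methyl-5-(propan-2-yl)cyclopent-1-en-1-yl]ethan-1-one, via ethoxyvinyl carbinol 7 (not isolated)
Conditions: i-PrMgCl, LaCl3·2LiCl, THF, −78 → 0 °C; then 0.5 M aq. HCl, 0 °C
Reagents that add atoms: isopropylmagnesium chloride, CC(C)[Mg]Cl; water, O
Why: Lanthanide-mediated Grignard 1,2-addition (suppresses enolisation and reduction) anti to the C2 silyloxy group, as is usual for 4-silyloxycyclopentenones, sets C4 with isopropyl α and oxygen β. Brief aqueous acid hydrolyses the enol ether to the acetyl group.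

Step 6
Reactants: 8 1-[(3R,5R)-3-(tert-butyldimethylsilyloxy)-5-hydroxy-2-methyl-5-(propan-2-yl)cyclopent-1-en-1-yl]ethan-1-one
Product: 9 1-[(3R,5R)-3-(tert-butyldimethylsilyloxy)-2-methyl-5-(propan-2-yl)-5-(trimethylsilyloxy)cyclopent-1-en-1-yl]ethan-1-one
Conditions: TMSOTf, 2,6-lutidine, CH2Cl2, −78 °C
Reagents that add atoms: trimethylsilyl triflate, C[Si](C)(C)OS(=O)(=O)C(F)(F)F
Why: Silylation of the tertiary alcohol; with lutidine at −78 °C the ketone is not enolised. TMS is chosen so that it later leaves together with the enol silyl group and frees the C4 hydroxyl for step 15.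

Step 7
Reactants: 9 1-[(3R,5R)-3-(tert-butyldimethylsilyloxy)-2-methyl-5-(propan-2-yl)-5-(trimethylsilyloxy)cyclopent-1-en-1-yl]ethan-1-one
Product: 10 (1R)-1-[(3R,5R)-3-(tert-butyldimethylsilyloxy)-2-methyl-5-(propan-2-yl)-5-(trimethylsilyloxy)cyclopent-1-en-1-yl]ethan-1-ol
Conditions: (S)-Me-CBS (20 mol%), BH3·SMe2, THF, −30 °C
Reagents that add atoms: none
Why: Corey–Bakshi–Shibata 1,2-reduction of an alkenyl methyl ketone; with the alkenyl group as the large substituent the (S)-catalyst should give the (R)-carbinol. This temporary C6 centre is used in step 9 and erased in step 11.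

Step 8
Reactants: 10 (1R)-1-[(3R,5R)-3-(tert-butyldimethylsilyloxy)-2-methyl-5-(propan-2-yl)-5-(trimethylsilyloxy)cyclopent-1-en-1-yl]ethan-1-ol
Product: 11 (1R)-1-[(3R,5R)-3-(tert-butyldimethylsilyloxy)-2-methyl-5-(propan-2-yl)-5-(trimethylsilyloxy)cyclopent-1-en-1-yl]ethyl 2-diazoacetate
Conditions: TsNHN=CHCOCl, PhNMe2, CH2Cl2, 0 °C; then Et3N
Reagents that add atoms: glyoxylic acid chloride p-toluenesulfonylhydrazone, Cc1ccc(cc1)S(=O)(=O)NN=CC(Cl)=O
Why: Acylation of the secondary alcohol and base-induced loss of sulfinate give the diazoacetate in one flask; the amine-buffered conditions spare both silyl ethers.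

Step 9
Reactants: 11 (1R)-1-[(3R,5R)-3-(tert-butyldimethylsilyloxy)-2-methyl-5-(propan-2-yl)-5-(trimethylsilyloxy)cyclopent-1-en-1-yl]ethyl 2-diazoacetate
Product: 12 tricyclic γ-lactone: 1β-methyl-2β-(TBSO)-4α-isopropyl-4β-(TMSO)bicyclo[3.1.0]hexane with the cyclopropane (C1, C5, C10) on the α face, whose C5 substituent (6R)-CH(CH3)–O and C10 exo substituent C9(=O) are joined as the lactone
Conditions: Rh2(OAc)4 (1 mol%), CH2Cl2, 40 °C, slow addition
Reagents that add atoms: none
Why: Intramolecular Rh(II)-carbenoid cyclopropanation of an allylic diazoacetate closes the γ-lactone and the cyclopropane together, so C9 on C10 is necessarily cis to C6 on C5. Addition is expected on the α face, anti to both silyloxy groups, where the (R)-C6 methyl also lies on the convex side of the lactone; this sets C1, C5 and C10.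

Step 10
Reactants: 12 tricyclic γ-lactone (as in step 9)
Product: 13 diol: 5-[(1R)-1-hydroxyethyl]-10-exo-(hydroxymethyl)-1β-methyl-2β-(TBSO)-4α-isopropyl-4β-(TMSO)bicyclo[3.1.0]hexane
Conditions: LiAlH4, THF, 0 °C
Reagents that add atoms: none
Why: Hydride reduction of the lactone to the 1,4-diol; silyl ethers and the cyclopropane are inert.

Step 11
Reactants: 13 diol (as in step 10)
Product: 14 keto aldehyde: 5-acetyl-10-exo-formyl-1β-methyl-2β-(TBSO)-4α-isopropyl-4β-(TMSO)bicyclo[3.1.0]hexane
Conditions: (COCl)2, DMSO, CH2Cl2, −78 °C; then Et3N
Reagents that add atoms: none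
Why: Swern oxidation activates both hydroxyls before base is added, so the 1,4-diol goes to the dicarbonyl compound without passing through a lactol that would be oxidised back to the lactone.

Step 12
Reactants: 14 keto aldehyde (as in step 11)
Product: 15 ketone: 5-acetyl-1β-methyl-10-exo-[(E)-prop-1-en-1-yl]-2β-(TBSO)-4α-isopropyl-4β-(TMSO)bicyclo[3.1.0]hexane
Conditions: CrCl2, CH3CHI2, THF, rt
Reagents that add atoms: 1,1-diiodoethane, CC(I)I
Why: Takai olefination: the gem-dichromium reagent reacts with aldehydes much faster than with ketones and gives E-alkenes, which places the C8 methyl outside in the later boat transition state.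

Step 13
Reactants: 15 ketone (as in step 12)
Product: 17 hydroazulene diene: 6-(TBSO)-cyclohepta-5,9-diene core with 1β-methyl, 2β-OTBS, 4β-OTMS, 4α-isopropyl and 8α-methyl (8β-H), via silyl enol ether 16 (not isolated)
Conditions: LDA, THF, −78 °C; TBSCl, HMPA, −78 °C → rt; then PhMe, 100 °C
Reagents that add atoms: tert-butyldimethylsilyl chloride, CC(C)(C)[Si](C)(C)Cl
Why: The acetyl group can enolise only towards its methyl (C5 is quaternary), so O-silylation gives 16, whose siloxyvinyl group on C5 and E-propenyl group on C10 are cis on the cyclopropane. On heating, both vinyl groups fold over the three-membered ring and a concerted suprafacial [3,3] shift forms C7–C8 as the strained C5–C10 bond breaks; release of ring strain makes it irreversible. The closest known reaction type is the cis-divinylcyclopropane to cyclohepta-1,4-diene Cope rearrangement triggered by enol silylation of a 2-vinylcyclopropyl ketone. The seven-membered ring closes by ring expansion through a boat-shaped six-centre transition state, which forces both ring alkenes (C5=C6, C9=C10) to be cis. The one new stereocentre, C8, is controlled by the E geometry of the propenyl group in the boat: the methyl points outward and ends up α, trans to the C1 methyl, with the hydrogen β. C1, C2 and C4 are carried over unchanged. The step needs the cis arrangement of the two vinyl groups (secured by the lactone tether of 12), the E alkene (step 12), and a rearrangement faster than the homodienyl 1,5-hydrogen shift from the C1 methyl; that methyl lies under the forming bond, which is why about 100 °C is planned.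

Step 14
Reactants: 17 hydroazulene diene (as in step 13)
Product: 18 hydroxy ketone: trans-fused (5α-H) hydroazulen-6-one with 4β-OH, 4α-isopropyl, 2β-OTBS, 1β-methyl, 8α-methyl and the C9=C10 alkene
Conditions: TBAF (2.2 equiv), AcOH (2.5 equiv), THF, 0 °C
Reagents that add atoms: none
Why: Buffered fluoride cleaves the silyl enol ether and the tertiary TMS ether well before the hindered secondary TBS ether. Protonation at C5 is expected on the α face, away from the C1 methyl and the C4 oxygen, giving the trans-fused ketone, in which C6 also avoids the isopropyl group.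

Step 15
Reactants: 18 hydroxy ketone (as in step 14)
Product: 19 diol: 6α,4β-dihydroxy compound (6β-H), otherwise as 18
Conditions: Me4NBH(OAc)3, AcOH–MeCN, −30 → 0 °C
Reagents that add atoms: none
Why: Evans–Saksena reduction: the 4β-hydroxyl exchanges onto boron and delivers hydride intramolecularly to the β face of C6, giving the 1,3-anti diol (6α-OH), which an external hydride is not expected to give.

Step 16
Reactants: 19 diol (as in step 15)
Product: 20 anisoate: 6α-(4-methoxybenzoyloxy) compound with 4β-OH and 2β-OTBS
Conditions: 4-MeOC6H4COCl, pyridine, DMAP, CH2Cl2, rt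
Reagents that add atoms: 4-methoxybenzoyl chloride, COc1ccc(cc1)C(Cl)=O
Why: DMAP-catalysed acylation of the only secondary hydroxyl; the tertiary C4 hydroxyl should not react.

Step 17
Reactants: 20 anisoate (as in step 16)
Product: 21 diol: 2β,4β-dihydroxy 6α-anisoate
Conditions: HF·pyridine, THF, 0 °C → rt
Reagents that add atoms: none
Why: Acidic fluoride removes the TBS ether without the basic conditions that could move the anisoyl group; no epoxide is present yet.

Step 18
Reactants: 21 diol (as in step 17)
Product: 22 acetate: 2β-acetoxy-4β-hydroxy 6α-anisoate with the C9=C10 alkene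
Conditions: Ac2O, pyridine, DMAP (cat.), CH2Cl2, rt
Reagents that add atoms: acetic anhydride, CC(=O)OC(C)=O
Why: Acetylation of the secondary C2 hydroxyl; the tertiary C4 hydroxyl stays free, and the C10 hydroxyl does not yet exist, so no selectivity between C2 and C10 is needed.

Step 19
Reactants: 22 acetate (as in step 18)
Product: 24 allylic alcohol: 10β-hydroxy compound with the C8=C9 alkene, via allylic hydroperoxide 23 (not isolated)
Conditions: O2, hν, TPP (cat.), CH2Cl2, 0 °C; then PPh3
Reagents that add atoms: oxygen, O=O
Why: Schenck ene reaction of singlet oxygen: the only allylic hydrogen is the 8β-H, so oxygen adds to C10 on the β face (suprafacial) and the alkene shifts to C8=C9; phosphine reduces the hydroperoxide with retention.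

Step 20
Reactants: 24 allylic alcohol (as in step 19)
Product: 25 triethylsilyl ether: 10β-(triethylsilyloxy) compound
Conditions: TESCl, imidazole, DMF, rt
Reagents that add atoms: chlorotriethylsilane, CC[Si](Cl)(CC)CC
Why: Silylation of the secondary allylic hydroxyl (the tertiary one is inert under these conditions) removes its directing hydrogen bond and adds bulk to the β face.

Step 21
Reactants: 25 triethylsilyl ether (as in step 20)
Product: 26 epoxide: 8α,9α-epoxy-10β-(triethylsilyloxy) compound
Conditions: m-CPBA, NaHCO3, CH2Cl2, 0 °C
Reagents that add atoms: m-chloroperoxybenzoic acid, OOC(=O)c1cccc(Cl)c1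
Why: Prilezhaev epoxidation of the trisubstituted alkene anti to the adjacent silyloxy group and the C1 methyl, both β, should set C8 and C9 with the oxygen α.

Step 22
Reactants: 26 epoxide (as in step 21)
Product: 27 CNP0371526.1 (2β-acetoxy-8α,9α-epoxy-4β,10β-dihydroxy-6α-(4-methoxybenzoyloxy) trans-daucane)
Conditions: HF·pyridine, pyridine, THF, 0 °C
Reagents that add atoms: none
Why: Buffered fluoride removes the TES ether; base is avoided so that neither Payne rearrangement of the epoxy alcohol nor acetyl migration from C2 to C10 can start.

## Compound list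

1 | (R)-4-(tert-butyldimethylsilyloxy)cyclopent-2-en-1-one | O=C1C=C[C@H](O[Si](C)(C)C(C)(C)C)C1 | starting material
2 | (3R,4R)-4-(tert-butyldimethylsilyloxy)-3-methyl-1-(trimethylsilyloxy)cyclopent-1-ene | C[Si](C)(C)OC1=C[C@@H](C)[C@H](O[Si](C)(C)C(C)(C)C)C1 | intermediate
3 | (R)-4-(tert-butyldimethylsilyloxy)-3-methylcyclopent-2-en-1-one | O=C1C=C(C)[C@H](O[Si](C)(C)C(C)(C)C)C1 | intermediate
4 | (R)-4-(tert-butyldimethylsilyloxy)-2-iodo-3-methylcyclopent-2-en-1-one | O=C1C(I)=C(C)[C@H](O[Si](C)(C)C(C)(C)C)C1 | intermediate
5 | tributyl(1-ethoxyethenyl)stannane | CCCC[Sn](CCCC)(CCCC)C(=C)OCC | starting material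
6 | (R)-4-(tert-butyldimethylsilyloxy)-2-(1-ethoxyethenyl)-3-methylcyclopent-2-en-1-one | C=C(OCC)C1=C(C)[C@H](O[Si](C)(C)C(C)(C)C)CC1=O | intermediate
7 | (1R,4R)-4-(tert-butyldimethylsilyloxy)-2-(1-ethoxyethenyl)-3-methyl-1-(propan-2-yl)cyclopent-2-en-1-ol (not isolated) | C=C(OCC)C1=C(C)[C@H](O[Si](C)(C)C(C)(C)C)C[C@@]1(O)C(C)C | intermediate
8 | 1-[(3R,5R)-3-(tert-butyldimethylsilyloxy)-5-hydroxy-2-methyl-5-(propan-2-yl)cyclopent-1-en-1-yl]ethan-1-one | CC(=O)C1=C(C)[C@H](O[Si](C)(C)C(C)(C)C)C[C@@]1(O)C(C)C | intermediate
9 | 1-[(3R,5R)-3-(tert-butyldimethylsilyloxy)-2-methyl-5-(propan-2-yl)-5-(trimethylsilyloxy)cyclopent-1-en-1-yl]ethan-1-one | CC(=O)C1=C(C)[C@H](O[Si](C)(C)C(C)(C)C)C[C@@]1(O[Si](C)(C)C)C(C)C | intermediate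
10 | (1R)-1-[(3R,5R)-3-(tert-butyldimethylsilyloxy)-2-methyl-5-(propan-2-yl)-5-(trimethylsilyloxy)cyclopent-1-en-1-yl]ethan-1-ol | C[C@@H](O)C1=C(C)[C@H](O[Si](C)(C)C(C)(C)C)C[C@@]1(O[Si](C)(C)C)C(C)C | intermediate
11 | (1R)-1-[(3R,5R)-3-(tert-butyldimethylsilyloxy)-2-methyl-5-(propan-2-yl)-5-(trimethylsilyloxy)cyclopent-1-en-1-yl]ethyl 2-diazoacetate | C[C@@H](OC(=O)C=[N+]=[N-])C1=C(C)[C@H](O[Si](C)(C)C(C)(C)C)C[C@@]1(O[Si](C)(C)C)C(C)C | intermediate
12 | tricyclic γ-lactone (C6–O–C9(=O) bridge, (6R), cyclopropane on the α face; 1β-Me, 2β-OTBS, 4β-OTMS, 4α-iPr) | C[C@H]1OC(=O)[C@@H]2[C@@]3(C)[C@H](O[Si](C)(C)C(C)(C)C)C[C@@](O[Si](C)(C)C)(C(C)C)[C@@]123 | intermediate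
13 | diol: 5-[(1R)-1-hydroxyethyl]-10-exo-(hydroxymethyl)bicyclo[3.1.0]hexane (1β-Me, 2β-OTBS, 4β-OTMS, 4α-iPr) | C[C@@H](O)[C@]12[C@H](CO)[C@@]1(C)[C@H](O[Si](C)(C)C(C)(C)C)C[C@@]2(O[Si](C)(C)C)C(C)C | intermediate
14 | keto aldehyde: 5-acetyl-10-exo-formylbicyclo[3.1.0]hexane (1β-Me, 2β-OTBS, 4β-OTMS, 4α-iPr) | CC(=O)[C@]12[C@H](C=O)[C@@]1(C)[C@H](O[Si](C)(C)C(C)(C)C)C[C@@]2(O[Si](C)(C)C)C(C)C | intermediate
15 | ketone: 5-acetyl-10-exo-[(E)-prop-1-en-1-yl]bicyclo[3.1.0]hexane (1β-Me, 2β-OTBS, 4β-OTMS, 4α-iPr) | CC(=O)[C@]12[C@H](/C=C/C)[C@@]1(C)[C@H](O[Si](C)(C)C(C)(C)C)C[C@@]2(O[Si](C)(C)C)C(C)C | intermediate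
16 | silyl enol ether (cis-divinylcyclopropane): 5-[1-(tert-butyldimethylsilyloxy)ethenyl] analogue of 15 (not isolated) | C=C(O[Si](C)(C)C(C)(C)C)[C@]12[C@H](/C=C/C)[C@@]1(C)[C@H](O[Si](C)(C)C(C)(C)C)C[C@@]2(O[Si](C)(C)C)C(C)C | intermediate
17 | hydroazulene diene: C5=C6 silyl enol ether (6-OTBS), C9=C10 alkene, 1β-Me, 2β-OTBS, 4β-OTMS, 4α-iPr, 8α-Me | CC(C)(C)[Si](C)(C)OC1=C2[C@](O[Si](C)(C)C)(C(C)C)C[C@@H](O[Si](C)(C)C(C)(C)C)[C@]2(C)C=C[C@H](C)C1 | intermediate
18 | hydroxy ketone: trans-fused (5α-H) 6-ketone, 4β-OH, 4α-iPr, 2β-OTBS, 1β-Me, 8α-Me, C9=C10 | O=C1C[C@@H](C)C=C[C@]2(C)[C@@H]1[C@](O)(C(C)C)C[C@H]2O[Si](C)(C)C(C)(C)C | intermediate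
19 | diol: 6α-OH, 4β-OH, 2β-OTBS, C9=C10 | O[C@H]1C[C@@H](C)C=C[C@]2(C)[C@@H]1[C@](O)(C(C)C)C[C@H]2O[Si](C)(C)C(C)(C)C | intermediate
20 | anisoate: 6α-(4-methoxybenzoyloxy), 4β-OH, 2β-OTBS, C9=C10 | COc1ccc(C(=O)O[C@H]2C[C@@H](C)C=C[C@]3(C)[C@@H]2[C@](O)(C(C)C)C[C@H]3O[Si](C)(C)C(C)(C)C)cc1 | intermediate
21 | diol: 2β,4β-dihydroxy 6α-anisoate, C9=C10 | COc1ccc(C(=O)O[C@H]2C[C@@H](C)C=C[C@]3(C)[C@@H]2[C@](O)(C(C)C)C[C@H]3O)cc1 | intermediate
22 | acetate: 2β-acetoxy-4β-hydroxy 6α-anisoate, C9=C10 | COc1ccc(C(=O)O[C@H]2C[C@@H](C)C=C[C@]3(C)[C@@H]2[C@](O)(C(C)C)C[C@H]3OC(C)=O)cc1 | intermediate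
23 | allylic hydroperoxide: 10β-OOH, C8=C9 (not isolated) | COc1ccc(C(=O)O[C@H]2CC(C)=C[C@H](OO)[C@]3(C)[C@@H]2[C@](O)(C(C)C)C[C@H]3OC(C)=O)cc1 | intermediate
24 | allylic alcohol: 10β-OH, C8=C9 | COc1ccc(C(=O)O[C@H]2CC(C)=C[C@H](O)[C@]3(C)[C@@H]2[C@](O)(C(C)C)C[C@H]3OC(C)=O)cc1 | intermediate
25 | triethylsilyl ether: 10β-OTES, C8=C9 | COc1ccc(C(=O)O[C@H]2CC(C)=C[C@H](O[Si](CC)(CC)CC)[C@]3(C)[C@@H]2[C@](O)(C(C)C)C[C@H]3OC(C)=O)cc1 | intermediate
26 | epoxide: 8α,9α-epoxy-10β-OTES | COc1ccc(C(=O)O[C@H]2C[C@@]3(C)O[C@H]3[C@H](O[Si](CC)(CC)CC)[C@]3(C)[C@@H]2[C@](O)(C(C)C)C[C@H]3OC(C)=O)cc1 | intermediate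
27 | CNP0371526.1 | COc1ccc(C(=O)O[C@H]2C[C@@]3(C)O[C@H]3[C@H](O)[C@]3(C)[C@@H]2[C@](O)(C(C)C)C[C@H]3OC(C)=O)cc1 | target

## Step count and least certain steps

Total: 22 steps. Longest linear sequence: 22 steps (from 1; the route is fully linear).

**Step 13 (key step).** The C1 methyl is cis to both vinyl groups and lies under the forming C7–C8 bond, so the boat transition state is congested and the shift may be slow. If the temperature has to be raised, a homodienyl 1,5-hydrogen shift from the C1 methyl to a vinyl terminus could open the cyclopropane the wrong way, and the enol ether could be lost by adventitious hydrolysis. Fallback: run the rearrangement in the charge-accelerated mode. Starting from 15, KHMDS and 18-crown-6 in THF at −78 → 0 °C give the potassium enolate of 15 F1, a more electron-rich 2-oxido diene that should rearrange at lower temperature (by analogy with enolates outrunning silyl ketene acetals in Claisen rearrangements). The rearranged potassium enolate F2 is trapped with TBSCl, and the route is rejoined at 17.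

**Step 9.** The carbenoid may add with poor facial selectivity, since the α face carries the C4 isopropyl group, or be diverted into C–H insertion or dimerisation because the alkene is tetrasubstituted. Fallback: an intermolecular Michael-initiated ring closure. Starting from enone 9, the ylide made from 1-[(2E)-but-2-en-1-yl]thiolan-1-ium bromide F3 (from (E)-crotyl bromide and tetrahydrothiophene) with LiHMDS in THF at −78 → 0 °C adds to C1 anti to the C2 silyloxy group and closes the cyclopropane. This would give 15 directly, by-passing 10–14, but the cis arrangement at C10 is then no longer enforced and isomers would have to be separated.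

**Step 14.** Protonation at C5 may occur on the β face and give the cis ring fusion, or the basic fluoride may trigger retro-aldol or elimination at C4. Fallback: thermodynamic control on a protected ketone. Starting from 17, the crude cleavage product is re-silylated at C4 (N-trimethylsilylimidazole) to the 4-O-trimethylsilyl ketone F4, which has no free β-hydroxyl and can be equilibrated at C5 with DBU. Citric acid in methanol then removes the TMS group and the route is rejoined at 18.

**Step 19.** The cis-disubstituted alkene is a slow ene partner and oxygen must approach the β face, next to the C1 methyl and the C2 acetate; long irradiation may lead to unselective photo-oxidation. Fallback: directed epoxidation and isomerisation. Starting from diol 21, VO(acac)2 and t-BuOOH, directed by the homoallylic 2β-hydroxyl, should give the 9β,10β-epoxide diol F5. Acetylation (Ac2O, pyridine) gives the 9β,10β-epoxide acetate F6. TMSOTf and 2,6-lutidine followed by DBU should open the epoxide at C9 and remove the anti 8β-hydrogen, giving the bis-trimethylsilyl allylic ether F7. Citric acid in methanol returns the route at 24.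

**Step 21.** Facial selectivity may be poor, because the α face carries the C6 anisoate one carbon away from C8. Fallback: epoxidise at the ketone oxidation level. Starting from 24, Dess–Martin oxidation gives the C10 enone F8. Nucleophilic epoxidation (t-BuOOH, DBU) gives the 8α,9α-epoxy ketone F9. Reduction with NaBH4 and CeCl3, with hydride anti to the C1 methyl, returns the route at 27 without the silyl steps.

## Further compounds

F1 | step 13 | potassium enolate of 15 | C=C([O-])[C@]12[C@H](/C=C/C)[C@@]1(C)[C@H](O[Si](C)(C)C(C)(C)C)C[C@@]2(O[Si](C)(C)C)C(C)C.[K+]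
F2 | step 13 | rearranged potassium enolate (C5=C6 enolate of the hydroazulene) | [O-]C1=C2[C@](O[Si](C)(C)C)(C(C)C)C[C@@H](O[Si](C)(C)C(C)(C)C)[C@]2(C)C=C[C@H](C)C1.[K+]
F3 | step 9 | 1-[(2E)-but-2-en-1-yl]thiolan-1-ium bromide | C/C=C/C[S+]1CCCC1.[Br-]
F4 | step 14 | 4-O-trimethylsilyl ketone (trans-fused 6-ketone, 4β-OTMS, 2β-OTBS) | O=C1C[C@@H](C)C=C[C@]2(C)[C@@H]1[C@](O[Si](C)(C)C)(C(C)C)C[C@H]2O[Si](C)(C)C(C)(C)C
F5 | step 19 | 9β,10β-epoxide diol (2β,4β-dihydroxy 6α-anisoate) | COc1ccc(C(=O)O[C@H]2C[C@@H](C)[C@@H]3O[C@@H]3[C@]4(C)[C@@H]2[C@](O)(C(C)C)C[C@H]4O)cc1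
F6 | step 19 | 9β,10β-epoxide acetate (2β-acetoxy) | COc1ccc(C(=O)O[C@H]2C[C@@H](C)[C@@H]3O[C@@H]3[C@]4(C)[C@@H]2[C@](O)(C(C)C)C[C@H]4OC(C)=O)cc1
F7 | step 19 | bis-trimethylsilyl allylic ether (10β-OTMS, 4β-OTMS, C8=C9) | COc1ccc(C(=O)O[C@H]2CC(C)=C[C@H](O[Si](C)(C)C)[C@]3(C)[C@@H]2[C@](O[Si](C)(C)C)(C(C)C)C[C@H]3OC(C)=O)cc1
F8 | step 21 | C10 enone (C8=C9) | COc1ccc(C(=O)O[C@H]2CC(C)=CC(=O)[C@]3(C)[C@@H]2[C@](O)(C(C)C)C[C@H]3OC(C)=O)cc1
F9 | step 21 | 8α,9α-epoxy C10 ketone | COc1ccc(C(=O)O[C@H]2C[C@@]3(C)O[C@H]3C(=O)[C@]3(C)[C@@H]2[C@](O)(C(C)C)C[C@H]3OC(C)=O)cc1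
A1 | alternative 1 | siloxycyclopropane bridging C1 and C10 | COc1ccc(C(=O)O[C@H]2CC(C)=C[C@]4(O[Si](C)(C)C(C)(C)C)C[C@@]34[C@@H]2[C@](O)(C(C)C)C[C@H]3O)cc1
A2 | alternative 1 | dienol ether precursor (C1=C10 silyl enol ether, C8=C9 alkene) | COc1ccc(C(=O)O[C@H]2CC(C)=CC(O[Si](C)(C)C(C)(C)C)=C3[C@@H]2[C@](O)(C(C)C)C[C@H]3O)cc1
A3 | alternative 2 | cyclopentan-2-one with the C4 tertiary silyl ether, C6 ester and C10 silyl ether | CCOC(=O)[C@H]1[C@](O[Si](C)(C)C(C)(C)C)(C(C)C)CC(=O)[C@]1(C)CO[Si](c2ccccc2)(c2ccccc2)C(C)(C)C
A4 | alternative 2 | diazomethyl ketone precursor | CCOC(=O)[C@H]([C@@](C)(CO[Si](c1ccccc1)(c1ccccc1)C(C)(C)C)C(=O)C=[N+]=[N-])[C@H](O[Si](C)(C)C(C)(C)C)C(C)C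
A5 | alternative 3 | trans-fused hydroazulen-10-one with C2 and C4 hydroxyls | CC(C)(C)[Si](C)(C)O[C@H]2CC(C)=CC(=O)[C@]3(C)[C@@H]2[C@](O)(C(C)C)C[C@H]3O
A6 | alternative 3 | epoxy cyclodecenone precursor (C4–C5 epoxide, C10 enone) | CC(C)(C)[Si](C)(C)O[C@H]1CC(C)=CC(=O)C(C)[C@H](O)C[C@]2(C(C)C)O[C@H]12
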